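C5–C6 is cut first (chain numbered C1–C17 from the ring, after removing the two O-benzyl groups), then C13–C14 in the C12 half and the ring-carbon–C1 bond in the arylpentyl half.
Enabling feature: C1–C14 is an unbranched, heteroatom-free run of fourteen CH2 groups between the benzene-1,3-diol ring and the C15 carbinol. C6 can therefore be the terminal carbon of a monosubstituted alkene (latent primary borane) and C5 a primary bromide, five atoms from the ring and nine from C15–OH, with nothing close enough to chelate, eliminate or migrate.
Forward order: C4 epoxide + C8 Grignard reagent gives the C12 alkenol, and aryl Grignard reagent + C5 dibromide gives the arylpentyl bromide. A one-pot hydroboration/alkyl–alkyl Suzuki–Miyaura coupling then joins the halves directly at the alkane oxidation level, and hydrogenolysis frees the resorcinol. No ring is formed.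
Stereochemistry: the only stereocentre, C15 (S), is bought as (S)-1,2-epoxybutane. The epoxide is opened at its CH2, the C–O bond at the stereocentre is never broken, and the CIP order O > long chain > ethyl > H is unchanged, so S stays S.
Helpers: 9-BBN acts twice in the key step (C–B nucleophile at C6, transient B–O mask on C15–OH) and leaves on aqueous work-up. The benzyl ethers leave in the last step.

Key step: step 3

Assumption: (S)-1,2-epoxybutane of high enantiomeric purity and 1,3-bis(benzyloxy)-5-bromobenzene are taken as catalogue compounds.

Step 1
Reactants: 1 (S)-1,2-epoxybutane [(S)-2-ethyloxirane]; 2 8-bromooct-1-ene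
Product: 4 (S)-dodec-11-en-3-ol, via oct-7-en-1-ylmagnesium bromide 3 (not isolated)
Conditions: 2, Mg, THF, rt→40 °C; then CuI (10 mol %), 1, THF, −30→0 °C; aq NH4Cl
Reagents that add atoms: magnesium, [Mg] (stays only in intermediate 3)
Why: Copper-catalysed SN2 opening of a monosubstituted epoxide by a primary Grignard reagent takes place at the unhindered CH2, so the C–O bond at the stereocentre is untouched and the (S) configuration of 1 is carried unchanged into C3 of 4 (the later C15).

Step 2
Reactants: 5 1,3-bis(benzyloxy)-5-bromobenzene; 6 1,5-dibromopentane
Product: 8 1,3-bis(benzyloxy)-5-(5-bromopentyl)benzene, via 3,5-bis(benzyloxy)phenylmagnesium bromide 7 (not isolated)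
Conditions: 5, Mg, THF, reflux; then slow addition to 6 (4 equiv), Li2CuCl4 (3 mol %), THF, 0 °C→rt
Reagents that add atoms: magnesium, [Mg] (stays only in intermediate 7)
Why: This is a copper-catalysed Kumada-type coupling of an aryl Grignard reagent with a primary alkyl bromide, in which inverse addition to an excess of the cheap, distillable dibromide 6 should hold the reaction at mono-substitution, and benzyl ethers are inert to magnesium and to the organocopper species.

Step 3
Reactants: 4 (S)-dodec-11-en-3-ol; 8 1,3-bis(benzyloxy)-5-(5-bromopentyl)benzene
Product: 10 (S)-17-[3,5-bis(benzyloxy)phenyl]heptadecan-3-ol, via O-boryl B-alkyl-9-BBN adduct 9 (not isolated)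
Conditions: 4 (1.2 equiv), 9-BBN-H (2.2 equiv per 4), THF, 0 °C→rt until H2 evolution ends; then 8, Pd(OAc)2 (4 mol %), PCy3 (8 mol %), K3PO4·H2O (4 equiv), THF, rt; aq work-up
Reagents that add atoms: 9-borabicyclo[3.3.1]nonane (9-BBN-H), B1C2CCCC1CCC2 (boron and its bicycle stay only in intermediate 9; product 10 keeps one H)
Why: 9-BBN-H adds across the only C=C of 4 in the anti-Markovnikov sense and puts boron on the terminal carbon (the later C6), while a second equivalent turns the carbinol O–H into a B–O borinate with loss of H2, so that one reagent gives 9 both its nucleophilic site and a traceless mask for the alcohol. Hydroxide from K3PO4·H2O quaternises the trialkylborane, electron-rich Pd(0)/PCy3 enters the primary C–Br bond of 8 by an SN2-type oxidative addition, the primary alkyl group passes from the borate to palladium in preference to the hindered bridgehead B–C bonds, and reductive elimination from the dialkylpalladium forms the C5–C6 bond faster than β-hydride elimination because the phosphine is bulky and strongly donating. The closest known reaction type is the room-temperature alkyl–alkyl Suzuki–Miyaura coupling of B-alkyl-9-BBN reagents with unactivated primary alkyl bromides that bear β-hydrogens, and spending an extra equivalent of borane on a free hydroxyl is established practice in hydroboration/coupling sequences. No ring is closed and no stereocentre is created; the existing one lies nine CH2 groups from the reacting carbon and only its O–H bond is touched, so its configuration should be retained. The step needs terminal regioselectivity in the hydroboration (secured by the bulk of 9-BBN on a monosubstituted alkene), cross- rather than homo-coupling (secured by the fixed nucleophile/electrophile roles of borane and bromide, which two like terminal alkenes in a metathesis would lack) and two-electron rather than radical activation of C–Br (which avoids 1,5-hydrogen transfer from the benzylic C1–H to a C5 radical). The hydrated base and the aqueous work-up hydrolyse the B–O bond and return the free alcohol of 10, with the whole C17 chain already saturated.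

Step 4
Reactants: 10 (S)-17-[3,5-bis(benzyloxy)phenyl]heptadecan-3-ol
Product: 11 Hansfordiol C, 5-[(15S)-15-hydroxyheptadecyl]benzene-1,3-diol
Conditions: H2 (1 atm), 10 % Pd/C, EtOAc–MeOH, rt
Reagents that add atoms: none
Why: Catalytic hydrogenolysis over Pd/C cleaves only the benzylic C–O bonds of the two aryl benzyl ethers, whereas the unactivated secondary carbinol, its stereocentre and the arene are not affected under these mild conditions.

Compound list
1 | (S)-1,2-epoxybutane [(S)-2-ethyloxirane] | CC[C@H]1CO1 | starting material
2 | 8-bromooct-1-ene | C=CCCCCCCBr | starting material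
3 | oct-7-en-1-ylmagnesium bromide | C=CCCCCCC[Mg]Br | intermediate
4 | (S)-dodec-11-en-3-ol | CC[C@H](O)CCCCCCCC=C | intermediate
5 | 1,3-bis(benzyloxy)-5-bromobenzene | Brc1cc(OCc2ccccc2)cc(OCc2ccccc2)c1 | starting material
6 | 1,5-dibromopentane | BrCCCCCBr | starting material
7 | 3,5-bis(benzyloxy)phenylmagnesium bromide | Br[Mg]c1cc(OCc2ccccc2)cc(OCc2ccccc2)c1 | intermediate
8 | 1,3-bis(benzyloxy)-5-(5-bromopentyl)benzene | BrCCCCCc1cc(OCc2ccccc2)cc(OCc2ccccc2)c1 | intermediate
9 | (S)-9-{[12-(9-borabicyclo[3.3.1]nonan-9-yl)dodecan-3-yl]oxy}-9-borabicyclo[3.3.1]nonane (O-boryl B-alkyl-9-BBN adduct) | CC[C@H](OB1C2CCCC1CCC2)CCCCCCCCCB1C2CCCC1CCC2 | intermediate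
10 | (S)-17-[3,5-bis(benzyloxy)phenyl]heptadecan-3-ol | CC[C@H](O)CCCCCCCCCCCCCCc1cc(OCc2ccccc2)cc(OCc2ccccc2)c1 | intermediate
11 | Hansfordiol C, 5-[(15S)-15-hydroxyheptadecyl]benzene-1,3-diol | CC[C@H](O)CCCCCCCCCCCCCCc1cc(O)cc(O)c1 | target

Total step count: 4
Longest linear sequence: 3 (steps 1, 3, 4 or steps 2, 3, 4)

Steps most likely to fail

1. Step 3.
Risk: transmetalation may stall because the additional borinate and the borinic acid formed bind the base. β-Hydride elimination and hydrodebromination may also occur at the alkylpalladium stage.
Fallback (sets out from 4 and 8, returns at 10): the union is changed to a copper-catalysed Grignard–alkyl sulfonate coupling.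
- Hydroboration–oxidation of 4 (9-BBN-H, THF; NaOH, H2O2) should give (S)-dodecane-1,10-diol F1.
- Selective sulfonylation of its primary hydroxyl (TsCl 1.05 equiv, pyridine, CH2Cl2, 0 °C) should give (S)-10-hydroxydodecyl 4-methylbenzenesulfonate F2.
- Bromide 8 is converted with Mg in THF into 5-[3,5-bis(benzyloxy)phenyl]pentylmagnesium bromide F3.
- F2 is first deprotonated at its hydroxyl with one equivalent of MeMgCl. It is then treated with F3 and Li2CuCl4 (5 mol %) in THF at −30 °C→rt, which should deliver 10 after aqueous work-up.

2. Step 2.
Risk: the dibromide may react at both ends, the aryl Grignard reagent may homocouple oxidatively, and magnesium insertion into the electron-rich aryl bromide may be sluggish.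
Fallback (sets out from 5, returns at 8): the aryl–C1 bond is made by a B-alkyl Suzuki–Miyaura coupling instead.
- 5-Bromopent-1-ene is hydroborated with 9-BBN-H in THF to 9-(5-bromopentyl)-9-borabicyclo[3.3.1]nonane F4.
- F4 is coupled in the same flask with 5 (PdCl2(dppf) 3 mol %, K3PO4, THF–DMF–H2O, 50 °C).
- Palladium carrying dppf inserts only into the C(sp2)–Br bond, so the primary alkyl bromide should survive and 8 is reached directly.

3. Step 1.
Risk: Wurtz dimerisation may occur while the Grignard reagent forms. Magnesium bromide may open the epoxide competitively, or the epoxide may undergo Lewis-acid-induced rearrangement before C–C bond formation.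
Fallback (sets out from 1, returns at 4): the epoxide is opened with an acetylide and the unsaturation is then moved to the chain end.
- Oct-1-yne, n-BuLi and BF3·OEt2 in THF at −78 °C with 1 should give (S)-dodec-5-yn-3-ol F5.
- The alkyne zipper reaction (potassium 3-aminopropylamide in 1,3-diaminopropane, 0 °C→rt) should move the triple bond to the terminus and give (S)-dodec-11-yn-3-ol F6, with the carbinol protected as its alkoxide.
- Semihydrogenation (H2, Lindlar catalyst, quinoline, hexane) should give 4.

Further compounds
F1 | step 3 | (S)-dodecane-1,10-diol | CC[C@H](O)CCCCCCCCCO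
F2 | step 3 | (S)-10-hydroxydodecyl 4-methylbenzenesulfonate | CC[C@H](O)CCCCCCCCCOS(=O)(=O)c1ccc(C)cc1
F3 | step 3 | 5-[3,5-bis(benzyloxy)phenyl]pentylmagnesium bromide | Br[Mg]CCCCCc1cc(OCc2ccccc2)cc(OCc2ccccc2)c1
F4 | step 2 | 9-(5-bromopentyl)-9-borabicyclo[3.3.1]nonane | BrCCCCCB1C2CCCC1CCC2
F5 | step 1 | (S)-dodec-5-yn-3-ol | CC[C@H](O)CC#CCCCCCC
F6 | step 1 | (S)-dodec-11-yn-3-ol | CC[C@H](O)CCCCCCCC#C
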